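**Plan** (labdane numbering; TBS = tert-butyldimethylsilyl)

- Cuts: the C15 acetate and C19 ester are functional-group changes. C8=C17 goes back to a C8 ketone and C5–H to a C5 carbinol. Ring B is then opened at C5–C6, followed by C7–C8, C9–C10, C10–C20 and C4–C18. The side chain is cut at C9=C8 back to (S)-citronellol.
- Enabling feature: C5 lies between the two quaternary carbons C4 and C10. It can therefore be the carbonyl carbon of a ring A cyclohexanone whose two α-carbons are built by enolate chemistry. Its ketyl reaches the terminal carbon C6 of a vinyl ketone carried on C9 and closes ring B (20 → 21).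
- Forward order: the ring A keto ester is methylated at C4 and then C10. The citronellol-derived allyl carbonate is joined at C10, creating C9. The vinyl group is converted into the C8 vinyl ketone and ring B is closed at C5–C6. Dehydration, C5 reduction, C8 methylenation, deprotection and acetylation finish the route.
- Stereochemistry: C13 comes from (S)-citronellol. C4 comes from methylation of a valine-derived chiral enamine. C9 and C10 come from the iridium–phosphoramidite catalyst. C5 comes from hydrogen delivery to the α face (trans fusion). C9 is also the thermodynamic epimer next to the C8 ketone.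

Key step: step 13

Assumption: the auxiliary and ligand antipodes chosen for steps 2 and 9 are those expected to give the drawn configurations at C4 and at C9/C10; if the sense of induction proves opposite, the mirror-image auxiliary or ligand is used.

**Route**

Step 1
Reactants: 1 methyl 2-oxocyclohexane-1-carboxylate; 2 D-valine tert-butyl ester
Product: 3 methyl 2-{[(2R)-1-(tert-butoxy)-3-methyl-1-oxobutan-2-yl]amino}cyclohex-1-ene-1-carboxylate
Conditions: BF3·OEt2 (cat.), benzene, reflux, Dean–Stark
Reagents that add atoms: none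
Why: Acid-catalysed condensation of the β-keto ester with the primary amine gives the conjugated, hydrogen-bonded enamino ester, which places the valine stereocentre next to the future C4.

Step 2
Reactants: 3 methyl 2-{[(2R)-1-(tert-butoxy)-3-methyl-1-oxobutan-2-yl]amino}cyclohex-1-ene-1-carboxylate
Product: 5 methyl (1S)-1-methyl-2-oxocyclohexane-1-carboxylate, via methylated imine 4 (not isolated)
Conditions: LDA, toluene, HMPA (1 equiv), −78 °C; MeI, −78 → −40 °C; then 1 M aq citric acid, rt
Reagents that add atoms: methyl iodide, CI; water, O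
Why: Auxiliary-controlled alkylation of a chiral lithio-enamine, in which the lithium-chelated valine unit, in toluene–HMPA, directs methyl iodide to one face of C4 and sets C4 as (S), after which mild hydrolysis of the imine releases the keto ester and the auxiliary.

Step 3
Reactants: 5 methyl (1S)-1-methyl-2-oxocyclohexane-1-carboxylate
Product: 6 methyl (1S)-1,3-dimethyl-2-oxocyclohexane-1-carboxylate (both C3 epimers)
Conditions: LDA, THF, −78 °C; MeI, −78 → 0 °C
Reagents that add atoms: methyl iodide, CI
Why: Kinetic enolate alkylation, in which LDA can remove a proton only from C10 because C4 is quaternary, and the configuration formed at C10 is of no consequence since this carbon is enolised again in step 9.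

Step 4
Reactants: 7 (S)-citronellol
Product: 8 tert-butyl{[(3S)-3,7-dimethyloct-6-en-1-yl]oxy}dimethylsilane
Conditions: TBSCl, imidazole, CH2Cl2, rt
Reagents that add atoms: tert-butyldimethylsilyl chloride, CC(C)(C)[Si](C)(C)Cl
Why: Standard silylation of the primary alcohol gives an ether that survives every operation up to step 17 and leaves the C13 stereocentre untouched.

Step 5
Reactants: 8 tert-butyl{[(3S)-3,7-dimethyloct-6-en-1-yl]oxy}dimethylsilane
Product: 10 (4S)-6-[(tert-butyldimethylsilyl)oxy]-4-methylhexanal, via ozonide 9 (not isolated)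
Conditions: O3, CH2Cl2, −78 °C; PPh3, −78 °C → rt
Reagents that add atoms: ozone, [O-][O+]=O
Why: Ozonolysis with reductive work-up cleaves the trisubstituted alkene and leaves the aldehyde carbon that becomes C9.

Step 6
Reactants: 10 (4S)-6-[(tert-butyldimethylsilyl)oxy]-4-methylhexanal; 11 triethyl phosphonoacetate
Product: 12 ethyl (2E,6S)-8-[(tert-butyldimethylsilyl)oxy]-6-methyloct-2-enoate
Conditions: NaH, THF, 0 °C → rt
Reagents that add atoms: none
Why: Horner–Wadsworth–Emmons olefination of an unbranched aldehyde with the stabilised phosphonate anion gives the (E)-enoate needed for a linear (E)-allyl electrophile.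

Step 7
Reactants: 12 ethyl (2E,6S)-8-[(tert-butyldimethylsilyl)oxy]-6-methyloct-2-enoate
Product: 13 (2E,6S)-8-[(tert-butyldimethylsilyl)oxy]-6-methyloct-2-en-1-ol
Conditions: DIBAL-H (2.2 equiv), CH2Cl2, −78 °C; Rochelle salt
Reagents that add atoms: none
Why: DIBAL-H reduces the conjugated ester by 1,2-hydride addition to the allylic alcohol without touching the alkene or the silyl ether.

Step 8
Reactants: 13 (2E,6S)-8-[(tert-butyldimethylsilyl)oxy]-6-methyloct-2-en-1-ol
Product: 14 tert-butyl (2E,6S)-8-[(tert-butyldimethylsilyl)oxy]-6-methyloct-2-en-1-yl carbonate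
Conditions: Boc2O, DMAP (cat.), CH2Cl2, 0 °C → rt
Reagents that add atoms: di-tert-butyl dicarbonate, CC(C)(C)OC(=O)OC(=O)OC(C)(C)C
Why: DMAP-catalysed acylation gives the tert-butyl carbonate, whose leaving group releases only non-nucleophilic tert-butoxide in step 9 and so spares the non-enolisable β-keto ester from retro-Claisen cleavage.

Step 9
Reactants: 6 methyl (1S)-1,3-dimethyl-2-oxocyclohexane-1-carboxylate (both C3 epimers); 14 tert-butyl (2E,6S)-8-[(tert-butyldimethylsilyl)oxy]-6-methyloct-2-en-1-yl carbonate
Product: 15 methyl (1S,3R)-3-[(3S,6S)-8-[(tert-butyldimethylsilyl)oxy]-6-methyloct-1-en-3-yl]-1,3-dimethyl-2-oxocyclohexane-1-carboxylate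
Conditions: Ba(Ot-Bu)2 (0.6 equiv), iridacycle from [Ir(cod)Cl]2, BINOL-derived bis(1-arylethyl)amine phosphoramidite and n-PrNH2 (4 mol % Ir), THF, rt
Reagents that add atoms: none
Why: Iridium-catalysed asymmetric allylic alkylation of a preformed ketone enolate, in which the barium enolate (formed only at C10) attacks the substituted terminus of the (π-allyl)iridium complex to give the branched product, the catalyst fixing the allyl face (C9) and the enolate face (C10) in the bond that creates the vicinal tertiary/quaternary pair, while the remote C4 centre is expected to bias the enolate faces only weakly.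

Step 10
Reactants: 15 methyl (1S,3R)-3-[(3S,6S)-8-[(tert-butyldimethylsilyl)oxy]-6-methyloct-1-en-3-yl]-1,3-dimethyl-2-oxocyclohexane-1-carboxylate
Product: 17 methyl (1S,3R)-3-[(2R,5S)-7-[(tert-butyldimethylsilyl)oxy]-5-methyl-1-oxoheptan-2-yl]-1,3-dimethyl-2-oxocyclohexane-1-carboxylate, via ozonide 16 (not isolated)
Conditions: O3, CH2Cl2, −78 °C; PPh3, −78 °C → rt
Reagents that add atoms: ozone, [O-][O+]=O
Why: Ozonolysis of the only alkene with reductive work-up gives the C8 aldehyde under neutral conditions that do not epimerise C9.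

Step 11
Reactants: 17 methyl (1S,3R)-3-[(2R,5S)-7-[(tert-butyldimethylsilyl)oxy]-5-methyl-1-oxoheptan-2-yl]-1,3-dimethyl-2-oxocyclohexane-1-carboxylate; 18 vinylmagnesium bromide
Product: 19 methyl (1S,3R)-3-[(4R,7S)-9-[(tert-butyldimethylsilyl)oxy]-3-hydroxy-7-methylnon-1-en-4-yl]-1,3-dimethyl-2-oxocyclohexane-1-carboxylate (both carbinol epimers)
Conditions: THF, −78 °C; sat. aq NH4Cl at −78 °C
Reagents that add atoms: none
Why: Grignard 1,2-addition should occur at the aldehyde only, because the ring ketone is flanked by two quaternary carbons and the ester is neopentylic, and the uncontrolled carbinol centre is removed by oxidation in step 12.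

Step 12
Reactants: 19 methyl (1S,3R)-3-[(4R,7S)-9-[(tert-butyldimethylsilyl)oxy]-3-hydroxy-7-methylnon-1-en-4-yl]-1,3-dimethyl-2-oxocyclohexane-1-carboxylate
Product: 20 methyl (1S,3R)-3-[(4R,7S)-9-[(tert-butyldimethylsilyl)oxy]-7-methyl-3-oxonon-1-en-4-yl]-1,3-dimethyl-2-oxocyclohexane-1-carboxylate
Conditions: Dess–Martin periodinane, NaHCO3, CH2Cl2, 0 °C → rt; used at once
Reagents that add atoms: none
Why: Dess–Martin oxidation converts the allylic alcohol into the vinyl ketone under buffered, non-basic conditions that neither epimerise C9 nor add to the enone.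

Step 13
Reactants: 20 methyl (1S,3R)-3-[(4R,7S)-9-[(tert-butyldimethylsilyl)oxy]-7-methyl-3-oxonon-1-en-4-yl]-1,3-dimethyl-2-oxocyclohexane-1-carboxylate
Product: 21 methyl 15-[(tert-butyldimethylsilyl)oxy]-5α-hydroxy-8-oxo-17-norlabdan-19-oate
Conditions: SmI2 (2.5 equiv), t-BuOH (2 equiv), THF, −78 °C, slow addition of 20 (5 mM final); sat. aq NH4Cl at −78 °C
Reagents that add atoms: none
Why: Samarium(II), held between the C5 ketone and the C19 ester carbonyl, transfers one electron to give the C5 ketyl (an enone radical anion formed by competing electron transfer leads to the same bond), C5 adds to the unsubstituted enone β-carbon C6, and the resulting α-keto radical is reduced to the samarium(III) enolate of the C8 ketone, which t-BuOH protonates at C7. The closest known reaction type is the SmI2 ketyl–olefin (ketone–enone) reductive cyclisation that gives cyclic γ-hydroxy ketones. Ring B closes in the 6-endo-trig mode, both alkene carbons C6 and C7 ending inside the new ring, because attack at C7 (5-exo) would leave an unstabilised primary radical. The new stereocentre C5 is governed by the ring A chair and the C9/C10 centres: with the C9 chain equatorial in a chair-like transition state the O–Sm group is expected axial and anti to the C10 methyl, that is the trans-fused 5α-ol, but either epimer serves because C5 becomes sp2 in step 14. The step needs C5–C6 coupling to outrun 1,4-reduction and reductive dimerisation of the vinyl ketone, which the six-membered intramolecular path onto an unhindered CH2 terminus, chelation-assisted ketyl formation, high dilution and low temperature should secure, while the cold protic quench keeps the samarium alkoxide from retro-aldol cleavage of C4–C5.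

Step 14
Reactants: 21 methyl 15-[(tert-butyldimethylsilyl)oxy]-5α-hydroxy-8-oxo-17-norlabdan-19-oate
Product: 22 methyl 15-[(tert-butyldimethylsilyl)oxy]-8-oxo-17-norlabd-5-en-19-oate
Conditions: SOCl2, pyridine, CH2Cl2, −20 → 0 °C
Reagents that add atoms: none
Why: Pyridine-buffered E2 dehydration through the chlorosulfite, in which the axial 5α-oxygen is anti-periplanar to the axial 6β-hydrogen and the C5=C6 alkene is the only one possible because C4 and C10 carry no hydrogen, while the basic medium disfavours ionisation and methyl migration.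

Step 15
Reactants: 22 methyl 15-[(tert-butyldimethylsilyl)oxy]-8-oxo-17-norlabd-5-en-19-oate
Product: 23 methyl 15-[(tert-butyldimethylsilyl)oxy]-8-oxo-17-norlabdan-19-oate (5α-H, 9β side chain)
Conditions: Mn(dpm)3 (10 mol %), PhSiH3, TBHP, i-PrOH, rt
Reagents that add atoms: none
Why: Metal-hydride hydrogen-atom-transfer hydrogenation, in which a hydrogen atom adds to C6 and the tertiary C5 radical takes its hydrogen on the α face, opposite the axial C10 methyl and C4 ester, giving the thermodynamically preferred trans ring fusion.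

Step 16
Reactants: 23 methyl 15-[(tert-butyldimethylsilyl)oxy]-8-oxo-17-norlabdan-19-oate
Product: 24 methyl 15-[(tert-butyldimethylsilyl)oxy]labd-8(17)-en-19-oate
Conditions: Ph3PCH3Br, KOt-Bu, THF, 0 → 50 °C
Reagents that add atoms: methyltriphenylphosphonium bromide, C[P+](c1ccccc1)(c1ccccc1)c1ccccc1.[Br-]
Why: Wittig methylenation of the C8 ketone, a standard operation on 8-oxo-17-norlabdanes, in which the basic ylide can only preserve C9 because the equatorial side chain is the thermodynamically favoured epimer.

Step 17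
Reactants: 24 methyl 15-[(tert-butyldimethylsilyl)oxy]labd-8(17)-en-19-oate
Product: 25 methyl 15-hydroxylabd-8(17)-en-19-oate
Conditions: TBAF, THF, 0 °C → rt
Reagents that add atoms: none
Why: Fluoride-induced cleavage of the primary silyl ether leaves the hindered methyl ester and the exocyclic alkene untouched.

Step 18
Reactants: 25 methyl 15-hydroxylabd-8(17)-en-19-oate
Product: 26 15-hydroxylabd-8(17)-en-19-oic acid
Conditions: NaSEt, DMF, 100 °C; then 1 M HCl to pH 3
Reagents that add atoms: none
Why: The axial neopentylic ester resists saponification, so it is cleaved by SN2 attack of thiolate on the O-methyl group, which is insensitive to hindrance at C4 and cannot epimerise any centre.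

Step 19
Reactants: 26 15-hydroxylabd-8(17)-en-19-oic acid
Product: 27 15-acetoxylabd-8(17)-en-19-oic acid (target)
Conditions: Ac2O, pyridine, DMAP (cat.), CH2Cl2, 0 °C → rt; aqueous work-up
Reagents that add atoms: acetic anhydride, CC(=O)OC(C)=O
Why: Nucleophile-catalysed acetylation of the primary alcohol, any mixed anhydride of the hindered C19 acid being hydrolysed back at its acetyl carbonyl during aqueous work-up.

**Compound list**

1 | methyl 2-oxocyclohexane-1-carboxylate | COC(=O)C1CCCCC1=O | starting material
2 | D-valine tert-butyl ester | CC(C)[C@@H](N)C(=O)OC(C)(C)C | starting material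
3 | methyl 2-{[(2R)-1-(tert-butoxy)-3-methyl-1-oxobutan-2-yl]amino}cyclohex-1-ene-1-carboxylate | COC(=O)C1=C(N[C@H](C(C)C)C(=O)OC(C)(C)C)CCCC1 | intermediate
4 | tert-butyl (2R)-2-{[(2S)-2-(methoxycarbonyl)-2-methylcyclohexylidene]amino}-3-methylbutanoate (methylated imine) | CC(C)[C@@H](N=C1CCCC[C@]1(C)C(=O)OC)C(=O)OC(C)(C)C | intermediate (not isolated)
5 | methyl (1S)-1-methyl-2-oxocyclohexane-1-carboxylate | O=C1CCCC[C@]1(C)C(=O)OC | intermediate
6 | methyl (1S)-1,3-dimethyl-2-oxocyclohexane-1-carboxylate (both C3 epimers) | O=C1C(C)CCC[C@]1(C)C(=O)OC | intermediate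
7 | (S)-citronellol | CC(C)=CCC[C@H](C)CCO | starting material
8 | tert-butyl{[(3S)-3,7-dimethyloct-6-en-1-yl]oxy}dimethylsilane | CC(C)=CCC[C@H](C)CCO[Si](C)(C)C(C)(C)C | intermediate
9 | 3-{(3S)-5-[(tert-butyldimethylsilyl)oxy]-3-methylpentyl}-5,5-dimethyl-1,2,4-trioxolane (ozonide) | CC1(C)OC(CC[C@H](C)CCO[Si](C)(C)C(C)(C)C)OO1 | intermediate (not isolated)
10 | (4S)-6-[(tert-butyldimethylsilyl)oxy]-4-methylhexanal | O=CCC[C@H](C)CCO[Si](C)(C)C(C)(C)C | intermediate
11 | triethyl phosphonoacetate | CCOC(=O)CP(=O)(OCC)OCC | starting material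
12 | ethyl (2E,6S)-8-[(tert-butyldimethylsilyl)oxy]-6-methyloct-2-enoate | CCOC(=O)/C=C/CC[C@H](C)CCO[Si](C)(C)C(C)(C)C | intermediate
13 | (2E,6S)-8-[(tert-butyldimethylsilyl)oxy]-6-methyloct-2-en-1-ol | OC/C=C/CC[C@H](C)CCO[Si](C)(C)C(C)(C)C | intermediate
14 | tert-butyl (2E,6S)-8-[(tert-butyldimethylsilyl)oxy]-6-methyloct-2-en-1-yl carbonate | CC(C)(C)OC(=O)OC/C=C/CC[C@H](C)CCO[Si](C)(C)C(C)(C)C | intermediate
15 | methyl (1S,3R)-3-[(3S,6S)-8-[(tert-butyldimethylsilyl)oxy]-6-methyloct-1-en-3-yl]-1,3-dimethyl-2-oxocyclohexane-1-carboxylate | O=C1[C@](C)(CCC[C@]1(C)C(=O)OC)[C@@H](CC[C@H](C)CCO[Si](C)(C)C(C)(C)C)C=C | intermediate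
16 | 1,2,4-trioxolane (ozonide) of the vinyl group of 15 | O=C1[C@](C)(CCC[C@]1(C)C(=O)OC)[C@@H](CC[C@H](C)CCO[Si](C)(C)C(C)(C)C)C2OCOO2 | intermediate (not isolated)
17 | methyl (1S,3R)-3-[(2R,5S)-7-[(tert-butyldimethylsilyl)oxy]-5-methyl-1-oxoheptan-2-yl]-1,3-dimethyl-2-oxocyclohexane-1-carboxylate | O=C1[C@](C)(CCC[C@]1(C)C(=O)OC)[C@@H](CC[C@H](C)CCO[Si](C)(C)C(C)(C)C)C=O | intermediate
18 | vinylmagnesium bromide | C=C[Mg]Br | starting material
19 | methyl (1S,3R)-3-[(4R,7S)-9-[(tert-butyldimethylsilyl)oxy]-3-hydroxy-7-methylnon-1-en-4-yl]-1,3-dimethyl-2-oxocyclohexane-1-carboxylate (both carbinol epimers) | O=C1[C@](C)(CCC[C@]1(C)C(=O)OC)[C@@H](CC[C@H](C)CCO[Si](C)(C)C(C)(C)C)C(O)C=C | intermediate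
20 | methyl (1S,3R)-3-[(4R,7S)-9-[(tert-butyldimethylsilyl)oxy]-7-methyl-3-oxonon-1-en-4-yl]-1,3-dimethyl-2-oxocyclohexane-1-carboxylate | O=C1[C@](C)(CCC[C@]1(C)C(=O)OC)[C@@H](CC[C@H](C)CCO[Si](C)(C)C(C)(C)C)C(=O)C=C | intermediate
21 | methyl 15-[(tert-butyldimethylsilyl)oxy]-5α-hydroxy-8-oxo-17-norlabdan-19-oate (trans-fused, 13S) | O=C1CC[C@]2(O)[C@](C)(CCC[C@]2(C)C(=O)OC)[C@H]1CC[C@H](C)CCO[Si](C)(C)C(C)(C)C | intermediate
22 | methyl 15-[(tert-butyldimethylsilyl)oxy]-8-oxo-17-norlabd-5-en-19-oate | O=C1CC=C2[C@](C)(CCC[C@]2(C)C(=O)OC)[C@H]1CC[C@H](C)CCO[Si](C)(C)C(C)(C)C | intermediate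
23 | methyl 15-[(tert-butyldimethylsilyl)oxy]-8-oxo-17-norlabdan-19-oate (5α-H) | O=C1CC[C@@H]2[C@](C)(CCC[C@]2(C)C(=O)OC)[C@H]1CC[C@H](C)CCO[Si](C)(C)C(C)(C)C | intermediate
24 | methyl 15-[(tert-butyldimethylsilyl)oxy]labd-8(17)-en-19-oate | C=C1CC[C@@H]2[C@](C)(CCC[C@]2(C)C(=O)OC)[C@H]1CC[C@H](C)CCO[Si](C)(C)C(C)(C)C | intermediate
25 | methyl 15-hydroxylabd-8(17)-en-19-oate | C=C1CC[C@@H]2[C@](C)(CCC[C@]2(C)C(=O)OC)[C@H]1CC[C@H](C)CCO | intermediate
26 | 15-hydroxylabd-8(17)-en-19-oic acid | C=C1CC[C@@H]2[C@](C)(CCC[C@]2(C)C(=O)O)[C@H]1CC[C@H](C)CCO | intermediate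
27 | 15-acetoxylabd-8(17)-en-19-oic acid (4S,5R,9S,10R,13S) | C=C1CC[C@@H]2[C@](C)(CCC[C@]2(C)C(=O)O)[C@H]1CC[C@H](C)CCOC(C)=O | target

**Count**

Total steps: 19. Longest linear sequence: 16 (steps 4–19, from (S)-citronellol).

**Steps most likely to fail**

Step 9. The hindered tetrasubstituted enolate may react slowly, attack the unsubstituted allyl terminus, or be delivered to the wrong enolate face, giving the C10 epimer. The fallback makes the C9–C10 bond by conjugate addition and sets out from 5 and 10. The kinetic lithium enolate of 5 (LDA, THF, −78 °C) is added to aldehyde 10 to give the β-hydroxy ketone F1. This is dehydrated (MsCl, Et3N, then DBU) to the (E)-alkylidene ketone F2. Lithium divinylcuprate then adds to C9, and the C10 enolate so formed is trapped with MeI/HMPA. This reaches 15 together with its C10 epimer, which is removed by chromatography. Any C9 epimer is harmless, because C9 sits α to the C8 ketone and is equilibrated to the equatorial epimer at the stage of 23. This variant relies on substrate control at C10 and returns to the route at 15.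

Step 13. Electron transfer to the vinyl ketone may lead to 1,4-reduction or reductive dimerisation faster than the ketyl can add from the congested C5, or the samarium alkoxide may undergo retro-aldol cleavage. The fallback forms the same C5–C6 bond by a carbanion-type closure and sets out from 19. Silylation (TESCl, imidazole) gives the triethylsilyl ether F3. Hydroboration–oxidation (9-BBN, then NaBO3) gives the primary alcohol F4, and I2/PPh3/imidazole gives the primary iodide F5. A samarium Barbier cyclisation (SmI2, HMPA, THF) adds the C6 alkylsamarium to the C5 ketone and gives the bicyclic silyl ether F6. PPTS in methanol removes the triethylsilyl group selectively to give the diol F7. Dess–Martin oxidation of its secondary alcohol returns to the route at 21.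

Step 14. The hindered hydroxyl may fail to form the chlorosulfite, or C5 may ionise, with 1,2-shift of the anti-periplanar C10 methyl (backbone rearrangement) instead of loss of the C6 proton. The fallback removes the oxygen by a radical path and sets out from 21. Acylation with methyl chlorooxoacetate (DMAP, pyridine) gives the tert-alkyl methyl oxalate F8. Bu3SnH/AIBN in refluxing toluene (Barton–McCombie-type deoxygenation) then generates the C5 radical, which takes hydrogen on the α face. This returns to the route at 23, bypassing 22 and step 15.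

**Further compounds**

F1 | step 9 | methyl (1S)-3-{(4S)-6-[(tert-butyldimethylsilyl)oxy]-1-hydroxy-4-methylhexyl}-1-methyl-2-oxocyclohexane-1-carboxylate (aldol adduct, epimers at C3 and the carbinol) | O=C1C(CCC[C@]1(C)C(=O)OC)C(O)CC[C@H](C)CCO[Si](C)(C)C(C)(C)C
F2 | step 9 | methyl (1S,3E)-3-{(4S)-6-[(tert-butyldimethylsilyl)oxy]-4-methylhexylidene}-1-methyl-2-oxocyclohexane-1-carboxylate | O=C1/C(=C/CC[C@H](C)CCO[Si](C)(C)C(C)(C)C)CCC[C@]1(C)C(=O)OC
F3 | step 13 | triethylsilyl ether of 19 | O=C1[C@](C)(CCC[C@]1(C)C(=O)OC)[C@@H](CC[C@H](C)CCO[Si](C)(C)C(C)(C)C)C(O[Si](CC)(CC)CC)C=C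
F4 | step 13 | primary alcohol from hydroboration of F3 (C6–OH) | O=C1[C@](C)(CCC[C@]1(C)C(=O)OC)[C@@H](CC[C@H](C)CCO[Si](C)(C)C(C)(C)C)C(O[Si](CC)(CC)CC)CCO
F5 | step 13 | primary iodide from F4 (C6–I) | O=C1[C@](C)(CCC[C@]1(C)C(=O)OC)[C@@H](CC[C@H](C)CCO[Si](C)(C)C(C)(C)C)C(O[Si](CC)(CC)CC)CCI
F6 | step 13 | methyl 15-[(tert-butyldimethylsilyl)oxy]-5α-hydroxy-8-[(triethylsilyl)oxy]-17-norlabdan-19-oate | CC[Si](CC)(CC)OC1CC[C@]2(O)[C@](C)(CCC[C@]2(C)C(=O)OC)[C@H]1CC[C@H](C)CCO[Si](C)(C)C(C)(C)C
F7 | step 13 | methyl 15-[(tert-butyldimethylsilyl)oxy]-5α,8-dihydroxy-17-norlabdan-19-oate | OC1CC[C@]2(O)[C@](C)(CCC[C@]2(C)C(=O)OC)[C@H]1CC[C@H](C)CCO[Si](C)(C)C(C)(C)C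
F8 | step 14 | methyl oxalate of the C5 hydroxyl of 21 | O=C1CC[C@]2(OC(=O)C(=O)OC)[C@](C)(CCC[C@]2(C)C(=O)OC)[C@H]1CC[C@H](C)CCO[Si](C)(C)C(C)(C)C
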